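## Analysis of the target

Preluffariellolide A (20) is a monocyclic C25 terpenoid: a 2-hydroxy-2,6,6-trimethylcyclohexyl ring joined through a two-carbon tether to an all-E triene chain that ends in a primary allylic alcohol. The chain is numbered C1 (CH2OH) to C13 and the ring C14 (CH), C15 (methyl carbinol), C16 to C18 (CH2) and C19 (CMe2). The only stereocentres are the adjacent C14 and C15, both S, with the C15 hydroxyl trans and the C15 methyl cis to the chain on C14. The three trisubstituted alkenes (C2=C3, C6=C7, C10=C11) must stay E. Together with the allylic C1 oxygen and the tertiary C15 alcohol they exclude strong acids (cation-olefin cyclisation, ionisation, dehydration) and unselective electrophilic oxidants. The main difficulty is that C14 lies between two fully substituted carbons, so C13–C14 is the most congested bond in the molecule, and the ring offers no function other than the C15 hydroxyl from which to control the two stereocentres. The strategy rests on one feature: a temporary carbonyl at C16 makes C14 the β-carbon and C15 the α-carbon of a 2-methylcyclohexenone, so the chain can be delivered to a trigonal C14 and oxygen to an enolate carbon C15 in one operation. The price is that C16 must afterwards be returned to a methylene without disturbing the neighbouring tertiary alcohol or the alkenes.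

## Retrosynthetic reasoning

**20 to 19 (O–Si).** The C1 hydroxyl is masked as its tert-butyldimethylsilyl ether 19. The chain can then be carried as an organomagnesium reagent and through base, hydride and radical steps; the forward step is a fluoride cleavage that leaves the tertiary alcohol alone.

**19 to 16 (oxygen added at C16).** A carbonyl is placed on C16, leading back through xanthate 18 and diol 17 to the α-hydroxy ketone 16. C16 is the only ring position from which a carbonyl activates C14 (as β-carbon) and C15 (as α-carbon) together. Forward, the ketone is reduced, the secondary hydroxyl alone is converted into a thiocarbonyl derivative and removed by a radical chain; the C15–O bond is never touched, so C15 keeps its configuration.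

**16 to 5 and 14 (C13–C14 and C15–O).** Both bonds at the congested centre are cut together. This gives the achiral enone 5 and the complete C1–C13 chain as Grignard reagent 14. Cutting here, and not at C12–C13 or inside the ring, means nothing has to be coupled next to a finished quaternary-flanked C14: the nucleophile meets an sp2 carbon. The forward reaction must add 14 in 1,4-fashion to one face of C14 under a chiral copper catalyst, and then transfer oxygen to C15 of the magnesium enolate 15 on the face away from the new chain. Both stereocentres arise in this one flask.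

**5 to 2 and 3 (C18–C19 and C14=C15).** The enone is opened by a retro-aldol condensation to keto aldehyde 4 and by a retro-Michael step to enamine 2 and vinyl ketone 3; enamine 2 comes from aldehyde 1. The quaternary C19 is made by the Michael step, and the aldol step can close only one ring size, so the methyl ends on C15 without a regiochemical issue.

**14 to 11 (C–Mg, C–Br).** The Grignard reagent comes from bromide 13, and that from homoallylic alcohol 11 through mesylate 12. A primary sp3 bromide three bonds away from the nearest alkene inserts magnesium without allylic scrambling.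

**11 to 9 (C12–C13).** C13 is the one carbon that farnesol lacks. It is cut off as a methylene unit: alcohol 11 comes from terminal hydroboration of the 1,3-diene 10, which comes from methylenation of enal 9. This avoids displacement on an allylic C12 halide, where attack at C12 and at C10 would compete.

**9 to 6 (C12–O).** Enal 9 is the oxidation product of allylic alcohol 8, which arises by allylic oxidation of the E-methyl group at the far end of silyl ether 7, made from (2E,6E)-farnesol 6. All three E alkenes of the target are thus bought, not made.

## Alternatives that were turned down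

**Alternative 1: Birch reduction and group-selective epoxidation.**
- Disconnection: the C15–O bond is traced to an oxirane on a cyclohexa-1,4-diene obtained from an aromatic ring, with C13 present as a silyloxymethyl group.
- Forward key step: the achiral dienyl silyl ether A2 has two mirror-related trisubstituted alkenes. A chiral ketone-derived dioxirane would epoxidise one of them on the face away from the CH2OSi group to give A1, setting C14 and C15 together.
- For: the ring comes from a cheap arene. No surplus carbonyl has to be erased, since hydride opening of A1 at C16 gives the tertiary carbinol directly. The stereocentres are set on a small fragment whose enantiomeric purity can be checked before the chain is committed. On these points it is stronger than the chosen route.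
- Against: the reagent must at once choose between enantiotopic alkenes, choose one face and stop at the mono-epoxide. C19 in A1 still carries one methyl on an alkene, so the geminal dimethyl group needs further steps (for instance cyclopropanation and hydrogenolysis) before any chain alkene is present. The chain must then be joined at C13, a CH2 on a carbon flanked by two quaternary centres, which is a poor electrophile and demands a sulfone-type detour.
- Comparison: more steps follow its key step than the four that follow step 10, and the hardest junction remains unsolved. The chosen route instead forms the C13–C14 bond directly at a trigonal carbon.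

**Alternative 2: Diels–Alder ring synthesis with acetyl as latent hydroxyl.**
- Disconnection: C14–C19 and C15–C16 are cut.
- Forward key step: diene A4 and the E-configured keto enal A5 would combine under a chiral Lewis acid to give A3, in which the trans dienophile geometry becomes the trans C13/C15-substituent relationship. The acetyl group later becomes the hydroxyl by a Baeyer–Villiger oxidation with retention.
- For: the whole ring, the quaternary C19 and both stereocentres are made in one cycloaddition from very small pieces. In bond-forming density this is stronger than the chosen key step.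
- Against: A4 carries a cis methyl on its terminus, so the s-cis conformer is disfavoured and the diene is sluggish and prone to isomerise or polymerise under Lewis acids. The cycloaddition has to form a bond between the dimethylated terminus and the aldehyde-bearing carbon, next to a new quaternary centre. Regiochemistry depends on the catalyst binding the aldehyde and not the ketone of A5. Afterwards the ring alkene must be saturated, the aldehyde masked, the acetyl oxidised and hydrolysed, and the chain joined at C13 with the same neopentyl problem as in Alternative 1. The peracid step must also precede any chain alkene.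
- Comparison: the route is clearly longer after its key step and its key step is less secure. The chosen route brings the chain in intact and needs only the C16 erasure.

**Alternative 3: Amine-catalysed enolexo aldol closing C14–C15.**
- Disconnection: the ring bond C14–C15 is cut.
- Forward key step: the achiral keto aldehyde A7 would form an enamine at its aldehyde with an amino acid catalyst of the proline type. The enamine carbon C14 adds to the methyl ketone C15 to give the trans hydroxy aldehyde A6.
- For: a metal-free, inexpensive catalyst; the product carries exactly the ring of the target with both stereocentres and no extra oxygen; no tin and no deoxygenation. In reagent cost and in having no function to erase it is stronger than the chosen route.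
- Against: the enamine carbon is neopentyl (next to C19). The acceptor is a ketone and not an aldehyde. The product is a tertiary β-hydroxy aldehyde that can revert by retro-aldol or epimerise at C14, so stereochemical erosion is likely. A7 itself needs several steps. The chain must then be attached at C13, and C12 is allylic, so an allyl-metal addition would face α/γ ambiguity and an olefination would give a diene needing selective reduction.
- Comparison: about five further steps are needed to join the chain and the overall length is no shorter. The chosen route sets both centres in the fragment union itself and leaves no coupling next to C14.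

Key step: step 10

Remarks on the chemistry (assumptions):
- The sense of induction of the ferrocenyl diphosphine on this enone is assumed to follow that on simple cyclohexenones. The route is written with the (R,Sp) ligand, and its mirror image is used if the chain is found to enter the Re face of C14 instead of the required Si face.
- Reduction in step 11 is expected to give mainly the trans-diol (1R). Any C16 epimer is carried along, because C16 becomes a methylene in step 13.

## Route

Step 1
Reactants: 1 2-methylpropanal
Product: 2 1-(2-methylprop-1-en-1-yl)pyrrolidine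
Conditions: pyrrolidine, TsOH·H2O (cat.), cyclohexane, reflux, Dean–Stark; distillation
Reagents that add atoms: pyrrolidine, C1CCNC1
Why: Condensation of an α-branched aldehyde with a secondary amine, driven by removal of water, gives the enamine needed for a Stork enamine alkylation; the aldehyde has a single α-hydrogen, so only one enamine can form.

Step 2
Reactants: 2 1-(2-methylprop-1-en-1-yl)pyrrolidine; 3 pent-1-en-3-one
Product: 5 2,4,4-trimethylcyclohex-2-en-1-one, via 2,2-dimethyl-5-oxoheptanal 4 (not isolated)
Conditions: neat, 0 °C to rt; then 8 M HCl, rt; distillation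
Reagents that add atoms: none
Why: Stork enamine Michael addition forms C18–C19 and the quaternary C19; acid hydrolysis releases keto aldehyde 4, whose aldehyde cannot enolise and can be reached in a six-membered aldol condensation only by the ethyl-side enol, so the C14=C15 alkene forms with the methyl on C15 (Robinson-type annulation).

Step 3
Reactants: 6 (2E,6E)-farnesol
Product: 7 tert-butyldimethyl{[(2E,6E)-3,7,11-trimethyldodeca-2,6,10-trien-1-yl]oxy}silane
Conditions: TBSCl, imidazole, DMF, rt
Reagents that add atoms: tert-butyldimethylsilyl chloride, CC(C)(C)[Si](C)(C)Cl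
Why: Standard silylation of a primary allylic alcohol; the silyl ether tolerates the oxidation, ylide, borane, organomagnesium, hydride and radical steps that follow.

Step 4
Reactants: 7 tert-butyldimethyl{[(2E,6E)-3,7,11-trimethyldodeca-2,6,10-trien-1-yl]oxy}silane
Product: 8 (2E,6E,10E)-12-[(tert-butyldimethylsilyl)oxy]-2,6,10-trimethyldodeca-2,6,10-trien-1-ol
Conditions: SeO2 (cat.), tBuOOH, salicylic acid (cat.), CH2Cl2, 0 °C to rt; stopped at partial conversion, 7 recycled
Reagents that add atoms: tert-butyl hydroperoxide, CC(C)(C)OO
Why: Riley-type SeO2 allylic oxidation (ene reaction, then 2,3-sigmatropic shift) attacks the most electron-rich terminal alkene and oxidises its E-methyl group to the E-allylic alcohol; the C2=C3 alkene is deactivated by the allylic silyloxy group, and any enal 9 formed by over-oxidation is simply carried into step 5.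

Step 5
Reactants: 8 (2E,6E,10E)-12-[(tert-butyldimethylsilyl)oxy]-2,6,10-trimethyldodeca-2,6,10-trien-1-ol
Product: 9 (2E,6E,10E)-12-[(tert-butyldimethylsilyl)oxy]-2,6,10-trimethyldodeca-2,6,10-trienal
Conditions: MnO2, CH2Cl2, rt
Reagents that add atoms: none
Why: MnO2 oxidises allylic alcohols selectively to enals under neutral conditions and keeps the E geometry of the trisubstituted alkene.

Step 6
Reactants: 9 (2E,6E,10E)-12-[(tert-butyldimethylsilyl)oxy]-2,6,10-trimethyldodeca-2,6,10-trienal
Product: 10 tert-butyldimethyl{[(2E,6E,10E)-3,7,11-trimethyltrideca-2,6,10,12-tetraen-1-yl]oxy}silane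
Conditions: Ph3PCH3Br, KOtBu, THF, 0 °C; then 9, 0 °C to rt
Reagents that add atoms: methyltriphenylphosphonium bromide, C[P+](c1ccccc1)(c1ccccc1)c1ccccc1.[Br-]
Why: Wittig methylenation adds the missing carbon C13 by 1,2-attack of the unstabilised ylide on the enal; no stereocentre or alkene geometry is created or at risk.

Step 7
Reactants: 10 tert-butyldimethyl{[(2E,6E,10E)-3,7,11-trimethyltrideca-2,6,10,12-tetraen-1-yl]oxy}silane
Product: 11 (3E,7E,11E)-13-[(tert-butyldimethylsilyl)oxy]-3,7,11-trimethyltrideca-3,7,11-trien-1-ol
Conditions: Sia2BH (from BH3·THF and 2-methylbut-2-ene), THF, 0 °C; then NaOH, H2O2, 0 °C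
Reagents that add atoms: hydrogen peroxide, OO
Why: Anti-Markovnikov hydroboration–oxidation with a hindered dialkylborane attacks only the monosubstituted vinyl terminus of the diene and leaves the trisubstituted alkenes alone, the same selectivity that turns a methylenated terpene enal into its homoallylic alcohol.

Step 8
Reactants: 11 (3E,7E,11E)-13-[(tert-butyldimethylsilyl)oxy]-3,7,11-trimethyltrideca-3,7,11-trien-1-ol
Product: 13 {[(2E,6E,10E)-13-bromo-3,7,11-trimethyltrideca-2,6,10-trien-1-yl]oxy}(tert-butyl)dimethylsilane, via homoallylic mesylate 12 (not isolated)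
Conditions: MsCl, Et3N, CH2Cl2, −20 °C; then LiBr, THF, rt
Reagents that add atoms: lithium bromide, [Li+].[Br-]; methanesulfonyl chloride, CS(=O)(=O)Cl (its atoms remain only in intermediate 12)
Why: Sulfonylation followed by bromide displacement at an unhindered primary carbon; these non-acidic, phosphine-free conditions spare the allylic silyl ether, which a phosphonium bromide reagent could convert into an allylic bromide.

Step 9
Reactants: 13 {[(2E,6E,10E)-13-bromo-3,7,11-trimethyltrideca-2,6,10-trien-1-yl]oxy}(tert-butyl)dimethylsilane
Product: 14 (3E,7E,11E)-13-[(tert-butyldimethylsilyl)oxy]-3,7,11-trimethyltrideca-3,7,11-trien-1-ylmagnesium bromide (titrated Et2O solution, used at once)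
Conditions: Mg turnings (activated with a crystal of I2), Et2O, rt, slow addition of 13
Reagents that add atoms: magnesium, [Mg]
Why: Magnesium insertion into a primary alkyl bromide; diethyl ether is chosen because the following copper catalysis is eroded by THF, and the reagent is kept at or below room temperature so the slow homoallyl–cyclopropylmethyl interconversion cannot scramble the C10=C11 geometry.

Step 10
Reactants: 5 2,4,4-trimethylcyclohex-2-en-1-one; 14 (3E,7E,11E)-13-[(tert-butyldimethylsilyl)oxy]-3,7,11-trimethyltrideca-3,7,11-trien-1-ylmagnesium bromide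
Product: 16 (2R,3S)-3-[(3E,7E,11E)-13-[(tert-butyldimethylsilyl)oxy]-3,7,11-trimethyltrideca-3,7,11-trien-1-yl]-2-hydroxy-2,4,4-trimethylcyclohexan-1-one, via bromomagnesium enolate 15 (not isolated)
Conditions: CuBr·SMe2 (5 mol %), (R)-1-[(Sp)-2-(diphenylphosphino)ferrocenyl]ethyldicyclohexylphosphine (Josiphos, 6 mol %), 5 (slight excess), tBuOMe, −78 °C, 14 added over 3 h, then −60 °C; then 2-(benzenesulfonyl)-3-phenyloxaziridine, THF, −78 to −40 °C; aq NH4Cl at −40 °C
Reagents that add atoms: 2-(benzenesulfonyl)-3-phenyloxaziridine, O=S(=O)(c1ccccc1)N1OC1c1ccccc1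
Why: Transmetalation of 14 to the diphosphine-bound monovalent copper bromide gives a chiral alkylcopper species that binds the C14=C15 alkene of 5 as a π-complex, adds oxidatively to a trivalent copper σ-complex at C14 while magnesium holds the carbonyl oxygen, and reductively eliminates to form the C13–C14 bond and enolate 15. The closest known reaction type is the copper–ferrocenyl diphosphine catalysed enantioselective conjugate addition of Grignard reagents to cyclic enones with trapping of the magnesium enolate, combined with N-sulfonyloxaziridine hydroxylation of enolates; the 2,4,4-substitution makes this enone more hindered than the usual substrates. No ring is closed. C14 is set by the ligand, which has to deliver the chain to the Si face of C14. C15 is set by the substrate: in 15 the C15 methyl and the O–Mg group lie in the enolate plane, allylic 1,2-strain pushes the C14 chain pseudoaxial, and the bulky oxaziridine transfers oxygen to C15 from the opposite face, leaving hydroxyl trans and methyl cis to the chain. Three selectivities are needed: 1,4- over 1,2-addition, secured by copper catalysis, slow addition of 14 and a weakly coordinating ether at low temperature; a single enolate regioisomer, secured because 15 is formed regiospecifically and never equilibrated; and oxidation of the enolate in preference to the three trisubstituted alkenes, secured because the oxaziridine does not epoxidise unactivated alkenes at −78 °C. The cold quench protects the magnesium alkoxide of 16 from α-ketol rearrangement.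

Step 11
Reactants: 16 (2R,3S)-3-[(3E,7E,11E)-13-[(tert-butyldimethylsilyl)oxy]-3,7,11-trimethyltrideca-3,7,11-trien-1-yl]-2-hydroxy-2,4,4-trimethylcyclohexan-1-one
Product: 17 (1R,2R,3S)-3-[(3E,7E,11E)-13-[(tert-butyldimethylsilyl)oxy]-3,7,11-trimethyltrideca-3,7,11-trien-1-yl]-2,4,4-trimethylcyclohexane-1,2-diol
Conditions: NaBH4, MeOH, −20 to 0 °C
Reagents that add atoms: none
Why: Borohydride reduction of the C16 ketone; in either chair of 16 hydride should approach C16 from the face away from the C14 chain, giving mainly the trans-diol, and the new centre is erased in step 13 so its configuration is not critical.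

Step 12
Reactants: 17 (1R,2R,3S)-3-[(3E,7E,11E)-13-[(tert-butyldimethylsilyl)oxy]-3,7,11-trimethyltrideca-3,7,11-trien-1-yl]-2,4,4-trimethylcyclohexane-1,2-diol
Product: 18 O-{(1R,2R,3S)-3-[(3E,7E,11E)-13-[(tert-butyldimethylsilyl)oxy]-3,7,11-trimethyltrideca-3,7,11-trien-1-yl]-2-hydroxy-2,4,4-trimethylcyclohexyl} S-methyl carbonodithioate
Conditions: NaH (1.1 equiv), imidazole (cat.), THF, 0 °C; CS2; then MeI, 0 °C to rt
Reagents that add atoms: carbon disulfide, S=C=S; iodomethane, CI
Why: Xanthate formation for a Barton–McCombie deoxygenation: the more accessible and more acidic secondary alkoxide adds to CS2 and the dithiocarbonate anion is S-methylated; with only a slight excess of base the tertiary hydroxyl stays protonated, and the trans arrangement of the two oxygens disfavours closure to a cyclic thionocarbonate.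

Step 13
Reactants: 18 O-{(1R,2R,3S)-3-[(3E,7E,11E)-13-[(tert-butyldimethylsilyl)oxy]-3,7,11-trimethyltrideca-3,7,11-trien-1-yl]-2-hydroxy-2,4,4-trimethylcyclohexyl} S-methyl carbonodithioate
Product: 19 (1S,2S)-2-[(3E,7E,11E)-13-[(tert-butyldimethylsilyl)oxy]-3,7,11-trimethyltrideca-3,7,11-trien-1-yl]-1,3,3-trimethylcyclohexan-1-ol
Conditions: Bu3SnH, AIBN (cat.), toluene, 90 °C
Reagents that add atoms: none
Why: Barton–McCombie radical deoxygenation: the stannyl radical adds to C=S, fragmentation gives the secondary C16 radical and hydrogen transfer from Bu3SnH gives the methylene; a β-hydroxyl is not expelled from a carbon radical, tin hydride is kept concentrated enough to outrun 6-exo cyclisation onto C10=C11, and the temperature stays below that of Chugaev elimination.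

Step 14
Reactants: 19 (1S,2S)-2-[(3E,7E,11E)-13-[(tert-butyldimethylsilyl)oxy]-3,7,11-trimethyltrideca-3,7,11-trien-1-yl]-1,3,3-trimethylcyclohexan-1-ol
Product: 20 preluffariellolide A, (1S,2S)-2-[(3E,7E,11E)-13-hydroxy-3,7,11-trimethyltrideca-3,7,11-trien-1-yl]-1,3,3-trimethylcyclohexan-1-ol
Conditions: Bu4NF, THF, 0 °C to rt
Reagents that add atoms: none
Why: Fluoride cleavage of the primary silyl ether under non-acidic conditions, so the allylic alcohol, the tertiary alcohol and the alkenes are not exposed to ionising conditions.

## Compound list

1 | 2-methylpropanal | CC(C)C=O | starting material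
2 | 1-(2-methylprop-1-en-1-yl)pyrrolidine | CC(C)=CN1CCCC1 | intermediate
3 | pent-1-en-3-one | CCC(=O)C=C | starting material
4 | 2,2-dimethyl-5-oxoheptanal | CCC(=O)CCC(C)(C)C=O | intermediate (not isolated)
5 | 2,4,4-trimethylcyclohex-2-en-1-one | CC1=CC(C)(C)CCC1=O | intermediate
6 | (2E,6E)-farnesol, (2E,6E)-3,7,11-trimethyldodeca-2,6,10-trien-1-ol | C/C(=C\CO)CC/C=C(\C)CCC=C(C)C | starting material
7 | tert-butyldimethyl{[(2E,6E)-3,7,11-trimethyldodeca-2,6,10-trien-1-yl]oxy}silane | CC(C)=CCC/C(C)=C/CC/C(C)=C/CO[Si](C)(C)C(C)(C)C | intermediate
8 | (2E,6E,10E)-12-[(tert-butyldimethylsilyl)oxy]-2,6,10-trimethyldodeca-2,6,10-trien-1-ol | OC/C(C)=C/CC/C(C)=C/CC/C(C)=C/CO[Si](C)(C)C(C)(C)C | intermediate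
9 | (2E,6E,10E)-12-[(tert-butyldimethylsilyl)oxy]-2,6,10-trimethyldodeca-2,6,10-trienal | O=C/C(C)=C/CC/C(C)=C/CC/C(C)=C/CO[Si](C)(C)C(C)(C)C | intermediate
10 | tert-butyldimethyl{[(2E,6E,10E)-3,7,11-trimethyltrideca-2,6,10,12-tetraen-1-yl]oxy}silane | C=C/C(C)=C/CC/C(C)=C/CC/C(C)=C/CO[Si](C)(C)C(C)(C)C | intermediate
11 | (3E,7E,11E)-13-[(tert-butyldimethylsilyl)oxy]-3,7,11-trimethyltrideca-3,7,11-trien-1-ol | OCC/C(C)=C/CC/C(C)=C/CC/C(C)=C/CO[Si](C)(C)C(C)(C)C | intermediate
12 | (3E,7E,11E)-13-[(tert-butyldimethylsilyl)oxy]-3,7,11-trimethyltrideca-3,7,11-trien-1-yl methanesulfonate | CS(=O)(=O)OCC/C(C)=C/CC/C(C)=C/CC/C(C)=C/CO[Si](C)(C)C(C)(C)C | intermediate (not isolated)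
13 | {[(2E,6E,10E)-13-bromo-3,7,11-trimethyltrideca-2,6,10-trien-1-yl]oxy}(tert-butyl)dimethylsilane | BrCC/C(C)=C/CC/C(C)=C/CC/C(C)=C/CO[Si](C)(C)C(C)(C)C | intermediate
14 | (3E,7E,11E)-13-[(tert-butyldimethylsilyl)oxy]-3,7,11-trimethyltrideca-3,7,11-trien-1-ylmagnesium bromide | Br[Mg]CC/C(C)=C/CC/C(C)=C/CC/C(C)=C/CO[Si](C)(C)C(C)(C)C | intermediate
15 | bromomagnesium (3S)-3-[(3E,7E,11E)-13-[(tert-butyldimethylsilyl)oxy]-3,7,11-trimethyltrideca-3,7,11-trien-1-yl]-2,4,4-trimethylcyclohex-1-en-1-olate | CC(C)(C)[Si](C)(C)OC/C=C(\C)CC/C=C(\C)CC/C=C(\C)CC[C@H]1C(C)(C)CCC(O[Mg]Br)=C1C | intermediate (not isolated)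
16 | (2R,3S)-3-[(3E,7E,11E)-13-[(tert-butyldimethylsilyl)oxy]-3,7,11-trimethyltrideca-3,7,11-trien-1-yl]-2-hydroxy-2,4,4-trimethylcyclohexan-1-one | CC(C)(C)[Si](C)(C)OC/C=C(\C)CC/C=C(\C)CC/C=C(\C)CC[C@H]1C(C)(C)CCC(=O)[C@]1(C)O | intermediate
17 | (1R,2R,3S)-3-[(3E,7E,11E)-13-[(tert-butyldimethylsilyl)oxy]-3,7,11-trimethyltrideca-3,7,11-trien-1-yl]-2,4,4-trimethylcyclohexane-1,2-diol | CC(C)(C)[Si](C)(C)OC/C=C(\C)CC/C=C(\C)CC/C=C(\C)CC[C@H]1C(C)(C)CC[C@@H](O)[C@]1(C)O | intermediate
18 | O-{(1R,2R,3S)-3-[(3E,7E,11E)-13-[(tert-butyldimethylsilyl)oxy]-3,7,11-trimethyltrideca-3,7,11-trien-1-yl]-2-hydroxy-2,4,4-trimethylcyclohexyl} S-methyl carbonodithioate | CC(C)(C)[Si](C)(C)OC/C=C(\C)CC/C=C(\C)CC/C=C(\C)CC[C@H]1C(C)(C)CC[C@@H](OC(=S)SC)[C@]1(C)O | intermediate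
19 | (1S,2S)-2-[(3E,7E,11E)-13-[(tert-butyldimethylsilyl)oxy]-3,7,11-trimethyltrideca-3,7,11-trien-1-yl]-1,3,3-trimethylcyclohexan-1-ol | CC(C)(C)[Si](C)(C)OC/C=C(\C)CC/C=C(\C)CC/C=C(\C)CC[C@H]1C(C)(C)CCC[C@]1(C)O | intermediate
20 | preluffariellolide A, (1S,2S)-2-[(3E,7E,11E)-13-hydroxy-3,7,11-trimethyltrideca-3,7,11-trien-1-yl]-1,3,3-trimethylcyclohexan-1-ol | C/C(=C\CO)CC/C=C(\C)CC/C=C(\C)CC[C@H]1C(C)(C)CCC[C@]1(C)O | target

## Step count and risk

Total step count: 14. Longest linear sequence: 12 steps (steps 3 to 14, from 6); steps 1 and 2 form the short second branch that joins at step 10.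

**Step 10 (key step).** Three things may go wrong. Delivery of the chain to C14 may be slow, because the α-methyl group and the neighbouring quaternary C19 hinder π-complexation, so uncatalysed 1,2-addition and deprotonation of the enone at C17 can compete. Face discrimination by the ligand may be poor on this substitution pattern. Oxygen transfer to the aggregated magnesium enolate may be incomplete, with protonation to the unhydroxylated ketone or addition of the enolate to the sulfonylimine by-product.

The fallback sets out from 14 and comes back at 16. The α-methyl group is taken off the acceptor and brought in later: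
- 14 is added under the same copper–diphosphine catalysis to 4,4-dimethylcyclohex-2-en-1-one F1, an acceptor closer to the usual substrates.
- The resulting bromomagnesium enolate F2 is methylated in the flask (MeI, DMPU) to the trans-2-methyl ketone F3.
- Equilibrating silylation (TMSCl, NaI, Et3N, MeCN) converts F3 into the more substituted trimethylsilyl enol ether F4.
- MeLi in THF releases from it the lithium enolate F5, which is hydroxylated at −78 °C by the same oxaziridine to give 16.

Carbon–carbon bond formation, methylation and oxygenation are thereby separated, and a more reactive lithium enolate is oxidised, at the cost of two steps.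

**Step 12.** Regiocontrol of the thioacylation may fail. The neighbouring tertiary alkoxide can attack the xanthate with loss of methanethiolate and close a cyclic thionocarbonate, whose radical fragmentation would break the tertiary C15–O bond instead of the C16–O bond.

The fallback sets out from 17 and comes back at 19, so it also bypasses the tin hydride step:
- Selective mesylation of the secondary hydroxyl (MsCl, Et3N, CH2Cl2, −20 °C) gives the hydroxy mesylate F6.
- K2CO3 in MeOH closes the 15,16-epoxide F7 by backside attack of the C15 alkoxide, which the trans-diol geometry allows.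
- LiEt3BH in THF opens the epoxide at the less substituted C16 and gives 19 with the C15–O bond untouched.

**Step 4.** Site selectivity and conversion of the allylic oxidation may be poor: attack at internal allylic positions, over-oxidation beyond the enal, and much unreacted 7.

The fallback sets out from 7 and comes back at 9:
- NBS in aqueous THF at 0 °C gives the terminal bromohydrin F8.
- K2CO3 in MeOH closes it to the 10,11-epoxide F9.
- H5IO6 in THF/Et2O at 0 °C cleaves F9 to the trisnor aldehyde F10.
- A Wittig reaction of F10 with the stabilised ylide 2-(triphenylphosphoranylidene)propanal in warm toluene gives enal 9 with E geometry.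

## Further compounds

F1 | step 10 | 4,4-dimethylcyclohex-2-en-1-one | CC1(C)CCC(=O)C=C1
F2 | step 10 | bromomagnesium (3R)-3-[(3E,7E,11E)-13-[(tert-butyldimethylsilyl)oxy]-3,7,11-trimethyltrideca-3,7,11-trien-1-yl]-4,4-dimethylcyclohex-1-en-1-olate | CC(C)(C)[Si](C)(C)OC/C=C(\C)CC/C=C(\C)CC/C=C(\C)CC[C@H]1C(C)(C)CCC(O[Mg]Br)=C1
F3 | step 10 | (2R,3R)-3-[(3E,7E,11E)-13-[(tert-butyldimethylsilyl)oxy]-3,7,11-trimethyltrideca-3,7,11-trien-1-yl]-2,4,4-trimethylcyclohexan-1-one | CC(C)(C)[Si](C)(C)OC/C=C(\C)CC/C=C(\C)CC/C=C(\C)CC[C@H]1C(C)(C)CCC(=O)[C@@H]1C
F4 | step 10 | tert-butyldimethyl{[(2E,6E,10E)-3,7,11-trimethyl-13-[(1S)-2,6,6-trimethyl-3-(trimethylsilyloxy)cyclohex-2-en-1-yl]trideca-2,6,10-trien-1-yl]oxy}silane | CC(C)(C)[Si](C)(C)OC/C=C(\C)CC/C=C(\C)CC/C=C(\C)CC[C@H]1C(C)(C)CCC(O[Si](C)(C)C)=C1C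
F5 | step 10 | lithium (3S)-3-[(3E,7E,11E)-13-[(tert-butyldimethylsilyl)oxy]-3,7,11-trimethyltrideca-3,7,11-trien-1-yl]-2,4,4-trimethylcyclohex-1-en-1-olate | CC(C)(C)[Si](C)(C)OC/C=C(\C)CC/C=C(\C)CC/C=C(\C)CC[C@H]1C(C)(C)CCC(O[Li])=C1C
F6 | step 12 | (1R,2R,3S)-3-[(3E,7E,11E)-13-[(tert-butyldimethylsilyl)oxy]-3,7,11-trimethyltrideca-3,7,11-trien-1-yl]-2-hydroxy-2,4,4-trimethylcyclohexyl methanesulfonate | CC(C)(C)[Si](C)(C)OC/C=C(\C)CC/C=C(\C)CC/C=C(\C)CC[C@H]1C(C)(C)CC[C@@H](OS(C)(=O)=O)[C@]1(C)O
F7 | step 12 | tert-butyldimethyl{[(2E,6E,10E)-3,7,11-trimethyl-13-[(1R,2S,6S)-1,3,3-trimethyl-7-oxabicyclo[4.1.0]heptan-2-yl]trideca-2,6,10-trien-1-yl]oxy}silane (oxirane trans to the chain) | CC(C)(C)[Si](C)(C)OC/C=C(\C)CC/C=C(\C)CC/C=C(\C)CC[C@H]1C(C)(C)CC[C@@H]2O[C@]12C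
F8 | step 4 | (6E,10E)-3-bromo-12-[(tert-butyldimethylsilyl)oxy]-2,6,10-trimethyldodeca-6,10-dien-2-ol (racemic) | CC(C)(O)C(Br)CC/C(C)=C/CC/C(C)=C/CO[Si](C)(C)C(C)(C)C
F9 | step 4 | tert-butyl{[(2E,6E)-9-(3,3-dimethyloxiran-2-yl)-3,7-dimethylnona-2,6-dien-1-yl]oxy}dimethylsilane (racemic) | CC1(C)OC1CC/C(C)=C/CC/C(C)=C/CO[Si](C)(C)C(C)(C)C
F10 | step 4 | (4E,8E)-10-[(tert-butyldimethylsilyl)oxy]-4,8-dimethyldeca-4,8-dienal | O=CCC/C(C)=C/CC/C(C)=C/CO[Si](C)(C)C(C)(C)C
A1 | alternative 1 | triisopropyl{[(1R,2R,6S)-1,3-dimethyl-7-oxabicyclo[4.1.0]hept-3-en-2-yl]methoxy}silane (oxirane oxygen trans to the CH2OSi group) | CC(C)[Si](C(C)C)(C(C)C)OC[C@H]1C(C)=CC[C@@H]2O[C@]12C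
A2 | alternative 1 | [(2,6-dimethylcyclohexa-2,5-dien-1-yl)methoxy]triisopropylsilane | CC(C)[Si](C(C)C)(C(C)C)OCC1C(C)=CCC=C1C
A3 | alternative 2 | (1S,6S)-6-acetyl-2,2,6-trimethylcyclohex-3-ene-1-carbaldehyde | O=C[C@H]1C(C)(C)C=CC[C@]1(C)C(C)=O
A4 | alternative 2 | 4-methylpenta-1,3-diene | CC(C)=CC=C
A5 | alternative 2 | (E)-3-methyl-4-oxopent-2-enal | CC(=O)/C(C)=C/C=O
A6 | alternative 3 | (1S,2S)-2-hydroxy-2,6,6-trimethylcyclohexane-1-carbaldehyde | O=C[C@H]1C(C)(C)CCC[C@]1(C)O
A7 | alternative 3 | 3,3-dimethyl-7-oxooctanal | O=CCC(C)(C)CCCC(C)=O
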